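**Retrosynthetic overview**

- Target ⇒ nickel-catalysed sp2–sp3 coupling (C1'–C2') of an (E)-alkenylalane, made by methylalumination of a C18 homopropargylic alcohol, with 2-(bromomethyl)-3-methyl-1,4-naphthoquinone.
- Bromomethylquinone ⇒ 2,3-dimethyl-1,4-naphthoquinone ⇒ two-carbon ring expansion of benzocyclobutenone with but-2-yne (nickel insertion into the acyl–CH2 bond), then para-oxygenation.
- Homopropargylic alcohol ⇒ asymmetric propargylboration of (3R,7R)-3,7,11-trimethyldodecanal (sets 5'S).
- Aldehyde ⇒ double asymmetric hydrogenation of the (2E,6E)-dienol (sets 7'R and 11'R) ⇒ two alkyne methylalumination/chain-extension cycles from 1-bromo-4-methylpentane.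
- Ring order: the benzene ring is bought (bromobenzene); the four-membered ring is made first (benzyne + ketene acetal) and is then expanded to the six-membered quinone ring.

Assumption: side-chain locants (1'–16') count from the quinone; the target is 2-[(2E,5S,7R,11R)-5-hydroxy-3,7,11,15-tetramethylhexadec-2-en-1-yl]-3-methylnaphthalene-1,4-dione. Building blocks with three or more carbons are numbered as starting materials; one- and two-carbon donors (AlMe3, lithium acetylide, oxirane, formaldehyde) are listed as reagents.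

**Route**

Step 1
Reactants: 1 1-bromo-4-methylpentane
Product: 2 6-methylhept-1-yne
Conditions: LiC≡CH·H2NCH2CH2NH2 (1.3 equiv), DMSO, 10 → 23 °C
Reagents that add atoms: lithium acetylide ethylenediamine complex, [Li+].[C-]#C.NCCN
Why: SN2 alkylation of lithium acetylide by a primary bromide in DMSO (acetylide alkylation); no stereocentre is involved.

Step 2
Reactants: 2 6-methylhept-1-yne
Product: 5 (3E)-4,8-dimethylnon-3-en-1-ol, via alkenylalane 3 (not isolated), via lithium alanate 4 (not isolated)
Conditions: AlMe3 (2 equiv), Cp2ZrCl2 (0.25 equiv), CH2Cl2, 0 → 23 °C; evaporate, hexane; n-BuLi, −78 → 0 °C; oxirane, THF, −30 → 0 °C; 1 M HCl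
Reagents that add atoms: trimethylaluminium, C[Al](C)C; oxirane, C1CO1
Why: Negishi zirconium-catalysed syn-methylalumination puts CH3 on the internal and Al on the terminal alkyne carbon, and the derived alanate opens oxirane with retention, so the trisubstituted alkene is formed ≥98% E.

Step 3
Reactants: 5 (3E)-4,8-dimethylnon-3-en-1-ol
Product: 7 (5E)-6,10-dimethylundec-5-en-1-yne, via homoallylic tosylate 6 (not isolated)
Conditions: n-BuLi (1.0 equiv), THF, −78 → 0 °C; TsCl (1.0 equiv), 0 °C; then DMSO, LiC≡CH·H2NCH2CH2NH2 (2 equiv), 23 °C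
Reagents that add atoms: lithium acetylide ethylenediamine complex, [Li+].[C-]#C.NCCN
Why: The lithium alkoxide is tosylated in the flask and the primary tosylate is displaced by lithium acetylide (SN2 acetylide alkylation), leaving the remote E-alkene untouched.

Step 4
Reactants: 7 (5E)-6,10-dimethylundec-5-en-1-yne
Product: 10 (2E,6E)-3,7,11-trimethyldodeca-2,6-dien-1-ol, via dienylalane 8 (not isolated), via lithium alanate 9 (not isolated)
Conditions: AlMe3 (2 equiv), Cp2ZrCl2 (0.25 equiv), CH2Cl2, 0 → 23 °C; evaporate, hexane; n-BuLi, −78 → 0 °C; (CH2O)n, THF, 23 °C; 1 M HCl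
Reagents that add atoms: trimethylaluminium, C[Al](C)C; paraformaldehyde (as formaldehyde), C=O
Why: A second Negishi syn-methylalumination, chemoselective for the terminal alkyne, followed by hydroxymethylation of the alanate with retention gives the 2E allylic alcohol.

Step 5
Reactants: 10 (2E,6E)-3,7,11-trimethyldodeca-2,6-dien-1-ol
Product: 11 (3R,7R)-3,7,11-trimethyldodecan-1-ol
Conditions: H2 (50 bar), [Ir(cod)(L*)]BArF (1 mol%; L* = 2-phenyl-5,6,7,8-tetrahydroquinolin-8-yl di-tert-butylphosphinite, the enantiomer that takes (2E,6E)-farnesol to the 3R,7R alcohol; BArF = B[3,5-(CF3)2C6H3]4), CH2Cl2, 23 °C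
Reagents that add atoms: none
Why: Iridium N,P-catalysed asymmetric hydrogenation of trisubstituted alkenes (Pfaltz type); both E-alkenes present the same enantioface to the catalyst, so C3 and C7 are set R,R under catalyst control as in the farnesol precedent.

Step 6
Reactants: 11 (3R,7R)-3,7,11-trimethyldodecan-1-ol
Product: 12 (3R,7R)-3,7,11-trimethyldodecanal
Conditions: TEMPO (10 mol%), PhI(OAc)2 (1.1 equiv), CH2Cl2, 23 °C
Reagents that add atoms: none
Why: Oxoammonium (TEMPO) oxidation stops at the aldehyde, and the β-stereocentre cannot epimerise.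

Step 7
Reactants: 12 (3R,7R)-3,7,11-trimethyldodecanal; 13 3-bromoprop-1-yne
Product: 16 (4S,6R,10R)-6,10,14-trimethylpentadec-1-yn-4-ol, via allenylmagnesium bromide 14 (not isolated), via B-allenyldiisopinocampheylborane 15 (not isolated)
Conditions: 13, Mg, HgCl2 (1 mol%), Et2O, 0 °C; (+)-Ipc2BOMe [from (−)-α-pinene], −78 → 23 °C; 12, −78 °C; NaOH, H2O2, 0 → 23 °C
Reagents that add atoms: none
Why: Brown asymmetric propargylboration (SE2' transfer from the allenylborane through a chair six-membered transition state); the (+)-Ipc2B reagent delivers the propargyl group to the Re face, by analogy with the facial sense of the Brown allylboration, which sets C4 as S under reagent control.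

Step 8
Reactants: 17 bromobenzene; 18 1,1-dimethoxyethene
Product: 21 bicyclo[4.2.0]octa-1,3,5-trien-7-one (benzocyclobutenone), via benzyne 19 (not isolated), via benzocyclobutenone dimethyl acetal 20 (not isolated)
Conditions: NaNH2 (2 equiv), THF, reflux; then 1 M HCl, 23 °C
Reagents that add atoms: water, O
Why: Dehydrobromination gives benzyne, which adds the electron-rich ketene acetal in a polar [2+2] cycloaddition, and acid hydrolysis of the acetal unveils the strained ketone (benzyne/ketene-acetal route to benzocyclobutenones).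

Step 9
Reactants: 21 bicyclo[4.2.0]octa-1,3,5-trien-7-one; 22 but-2-yne
Product: 25 2,3-dimethylnaphthalene-1,4-dione, via 2,3-dimethylnaphthalen-1(4H)-one 23 (not isolated), via 2,3-dimethylnaphthalen-1-ol 24 (not isolated)
Conditions: Ni(cod)2 (10 mol%), PCy3 (20 mol%), 22 (3 equiv), toluene, 80 °C, sealed tube; then DMF, Co(salen) (5 mol%), O2 (1 atm), 23 °C
Reagents that add atoms: dioxygen, O=O
Why: Proposed new method: zerovalent nickel inserts oxidatively into the strained acyl–CH2 bond (C1–C2) of 21 to give a nickela-indanone (or, equivalently, carbonyl/alkyne oxidative cyclisation followed by β-carbon elimination), 1,2-insertion of but-2-yne and C–C reductive elimination expand the four-membered ring to the six-membered enone 23, aromatisation to 24 drives turnover, and Co(salen)/O2 then oxygenates the free para position in the same flask; the pathway is organometallic, since 80 °C is far below the thermal ring opening of 21; the closest known reaction types are the nickel-catalysed cyclobutenone + alkyne → phenol ring expansion, rhodium-catalysed C–C activation/insertion of benzocyclobutenones with tethered alkynes, and Co(salen)/O2 oxidation of 1-naphthols to 1,4-quinones.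

Step 10
Reactants: 25 2,3-dimethylnaphthalene-1,4-dione
Product: 26 2-(bromomethyl)-3-methylnaphthalene-1,4-dione
Conditions: NBS (1.0 equiv), AIBN (5 mol%), PhCF3, 85 °C, stopped at about 70% conversion
Reagents that add atoms: N-bromosuccinimide, O=C1CCC(=O)N1Br
Why: Wohl–Ziegler radical bromination at the allylic-type quinone methyl; one equivalent of NBS and partial conversion hold it at the mono-bromide.

Step 11
Reactants: 16 (4S,6R,10R)-6,10,14-trimethylpentadec-1-yn-4-ol; 26 2-(bromomethyl)-3-methylnaphthalene-1,4-dione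
Product: 28 2-[(2E,5S,7R,11R)-5-hydroxy-3,7,11,15-tetramethylhexadec-2-en-1-yl]-3-methylnaphthalene-1,4-dione, via alkenylalane alkoxide 27 (not isolated)
Conditions: AlMe3 (3 equiv), Cp2ZrCl2 (0.25 equiv), CH2Cl2, 0 → 23 °C; excess AlMe3 removed in vacuo; 26, NiCl2(PPh3)2 (3 mol%)/n-BuLi (6 mol%), THF, 0 → 23 °C; 0.5 M HCl
Reagents that add atoms: trimethylaluminium, C[Al](C)C
Why: Negishi syn-methylalumination of the homopropargylic alkoxide fixes the 2'E geometry, and zerovalent-nickel-catalysed cross-coupling of the alkenylalane with the halomethylquinone (Lipshutz-type quinone allylation) proceeds with retention and touches no stereocentre.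

**Compound list**

1 | 1-bromo-4-methylpentane | CC(C)CCCBr | starting material
2 | 6-methylhept-1-yne | C#CCCCC(C)C | intermediate
3 | [(1E)-2,6-dimethylhept-1-en-1-yl]dimethylalumane | C[Al](C)/C=C(\C)CCCC(C)C | intermediate
4 | lithium butyl[(1E)-2,6-dimethylhept-1-en-1-yl]dimethylaluminate | [Li+].CCCC[Al-](C)(C)/C=C(\C)CCCC(C)C | intermediate
5 | (3E)-4,8-dimethylnon-3-en-1-ol | OCC/C=C(\C)CCCC(C)C | intermediate
6 | (3E)-4,8-dimethylnon-3-en-1-yl 4-methylbenzenesulfonate | Cc1ccc(cc1)S(=O)(=O)OCC/C=C(\C)CCCC(C)C | intermediate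
7 | (5E)-6,10-dimethylundec-5-en-1-yne | C#CCC/C=C(\C)CCCC(C)C | intermediate
8 | dimethyl[(1E,5E)-2,6,10-trimethylundeca-1,5-dien-1-yl]alumane | C[Al](C)/C=C(\C)CC/C=C(\C)CCCC(C)C | intermediate
9 | lithium butyldimethyl[(1E,5E)-2,6,10-trimethylundeca-1,5-dien-1-yl]aluminate | [Li+].CCCC[Al-](C)(C)/C=C(\C)CC/C=C(\C)CCCC(C)C | intermediate
10 | (2E,6E)-3,7,11-trimethyldodeca-2,6-dien-1-ol | OC/C=C(\C)CC/C=C(\C)CCCC(C)C | intermediate
11 | (3R,7R)-3,7,11-trimethyldodecan-1-ol | OCC[C@H](C)CCC[C@H](C)CCCC(C)C | intermediate
12 | (3R,7R)-3,7,11-trimethyldodecanal | O=CC[C@H](C)CCC[C@H](C)CCCC(C)C | intermediate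
13 | 3-bromoprop-1-yne | C#CCBr | starting material
14 | propa-1,2-dien-1-ylmagnesium bromide | C=C=C[Mg]Br | intermediate
15 | (propa-1,2-dien-1-yl)bis[(1S,2R,3S,5S)-2,6,6-trimethylbicyclo[3.1.1]heptan-3-yl]borane | C=C=CB([C@H]1C[C@H]2C[C@@H]([C@@H]1C)C2(C)C)[C@H]1C[C@H]2C[C@@H]([C@@H]1C)C2(C)C | intermediate
16 | (4S,6R,10R)-6,10,14-trimethylpentadec-1-yn-4-ol | C#CC[C@@H](O)C[C@H](C)CCC[C@H](C)CCCC(C)C | intermediate
17 | bromobenzene | Brc1ccccc1 | starting material
18 | 1,1-dimethoxyethene | C=C(OC)OC | starting material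
19 | benzyne | C1=CC=CC#C1 | intermediate
20 | 7,7-dimethoxybicyclo[4.2.0]octa-1,3,5-triene | COC1(OC)Cc2ccccc12 | intermediate
21 | bicyclo[4.2.0]octa-1,3,5-trien-7-one | O=C1Cc2ccccc12 | intermediate
22 | but-2-yne | CC#CC | starting material
23 | 2,3-dimethylnaphthalen-1(4H)-one | CC1=C(C)C(=O)c2ccccc2C1 | intermediate
24 | 2,3-dimethylnaphthalen-1-ol | Cc1cc2ccccc2c(O)c1C | intermediate
25 | 2,3-dimethylnaphthalene-1,4-dione | CC1=C(C)C(=O)c2ccccc2C1=O | intermediate
26 | 2-(bromomethyl)-3-methylnaphthalene-1,4-dione | CC1=C(CBr)C(=O)c2ccccc2C1=O | intermediate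
27 | {(1E,4S,6R,10R)-4-[(dimethylalumanyl)oxy]-2,6,10,14-tetramethylpentadec-1-en-1-yl}dimethylalumane | C[Al](C)/C=C(\C)C[C@@H](O[Al](C)C)C[C@H](C)CCC[C@H](C)CCCC(C)C | intermediate
28 | 2-[(2E,5S,7R,11R)-5-hydroxy-3,7,11,15-tetramethylhexadec-2-en-1-yl]-3-methylnaphthalene-1,4-dione | CC1=C(C/C=C(\C)C[C@@H](O)C[C@H](C)CCC[C@H](C)CCCC(C)C)C(=O)c2ccccc2C1=O | target

**Step count and risks**

Total step count: 11. Longest linear sequence: 8 (steps 1–7, then 11). The quinone branch is 3 steps (8–10).

The three steps most likely to fail: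

Step 9, the proposed nickel ring expansion with in-flask oxygenation. The risks are insertion into the acyl–aryl bond instead of C1–C2, which would lead to a 2-naphthol, and nickel-mediated cyclotrimerisation of but-2-yne. The fallback uses known chemistry (Dötz benzannulation). It sets out from but-2-yne 22, with commercial phenyllithium supplying the benzo ring in place of 21, and comes back to the route at 25. Phenyllithium is added to Cr(CO)6 in Et2O to give lithium benzoylpentacarbonylchromate F1, which is O-methylated with MeOTf to pentacarbonyl[methoxy(phenyl)methylidene]chromium F2. Warming F2 with 22 in THF at 50 °C gives 4-methoxy-2,3-dimethylnaphthalen-1-ol F3 (chromium-bound until work-up). (NH4)2Ce(NO3)6 in aqueous MeCN then oxidises F3 to 25.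

Step 10, the mono-bromination. The risks are over-bromination to the bis(bromomethyl)quinone and radical degradation of the quinone. The fallback brominates at the hydroquinone dimethyl ether level; it sets out from 25 and comes back at 26. Compound 25 is reduced with Na2S2O4 to 2,3-dimethylnaphthalene-1,4-diol F4 and methylated in the same flask (Me2SO4, KOH) to 1,4-dimethoxy-2,3-dimethylnaphthalene F5. NBS (1 equiv) with AIBN gives 2-(bromomethyl)-1,4-dimethoxy-3-methylnaphthalene F6, which is stable to chromatography. (NH4)2Ce(NO3)6 in MeCN/H2O at 0 °C returns 26.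

Step 11, the final union. The risks are interference by the free aluminium alkoxide, attack of residual AlMe3 on the quinone carbonyls, and reductive homocoupling of the bromide on nickel. The fallback joins the fragments at the hydroquinone dimethyl ether level with palladium and oxidises last; it sets out from 16 and 25 and comes back at 28. Alkenylalane 27, generated from 16 as in step 11, is coupled with 2-(bromomethyl)-1,4-dimethoxy-3-methylnaphthalene F6 (made from 25 as in the preceding fallback) using Pd(PPh3)4 in THF (Negishi alkenylalane–benzyl halide coupling). This gives (2E,5S,7R,11R)-1-(1,4-dimethoxy-3-methylnaphthalen-2-yl)-3,7,11,15-tetramethylhexadec-2-en-5-ol F7. (NH4)2Ce(NO3)6 in MeCN/H2O at 0 °C then unmasks the quinone to give 28.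

Further compounds

F1 | step 9 | lithium benzoylpentacarbonylchromate | [Li+].[O-]C(c1ccccc1)=[Cr](=C=O)(=C=O)(=C=O)(=C=O)=C=O
F2 | step 9 | pentacarbonyl[methoxy(phenyl)methylidene]chromium | COC(c1ccccc1)=[Cr](=C=O)(=C=O)(=C=O)(=C=O)=C=O
F3 | step 9 | 4-methoxy-2,3-dimethylnaphthalen-1-ol | COc1c(C)c(C)c(O)c2ccccc12
F4 | step 10 | 2,3-dimethylnaphthalene-1,4-diol | Cc1c(C)c(O)c2ccccc2c1O
F5 | step 10 | 1,4-dimethoxy-2,3-dimethylnaphthalene | COc1c(C)c(C)c(OC)c2ccccc12
F6 | step 10 | 2-(bromomethyl)-1,4-dimethoxy-3-methylnaphthalene | COc1c(C)c(CBr)c(OC)c2ccccc12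
F7 | step 11 | (2E,5S,7R,11R)-1-(1,4-dimethoxy-3-methylnaphthalen-2-yl)-3,7,11,15-tetramethylhexadec-2-en-5-ol | COc1c(C)c(C/C=C(\C)C[C@@H](O)C[C@H](C)CCC[C@H](C)CCCC(C)C)c(OC)c2ccccc12
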